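**Plan**
1. Retrosynthesis: cut the C19 acetate, then C12–C13 (Suzuki coupling; the butenolide enters as the preformed ring of 3-bromofuran-2(5H)-one), then C11=C12 back to a C9–CH2O handle.
2. Then cut C4–C5 and C9–C10 together: ring A (C1–C5, C10) closes through the C4–C5 bond in an epoxide-initiated cation–olefin cyclization whose cascade runs on to the C9–C10 bond, so the trans-decalin is complete in this step and no ring is closed after it.
3. Enabling feature: ring A carries the C3 carbinol next to the quaternary C4 (CH3-18, CH2O-19) and is trans-fused at C5/C10 to ring B, which carries the exocyclic C8=C17 methylene next to C9. These are the marks of an epoxide opened at C4 and of an allylsilane terminator (Me3Si on C17, lost in the step).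
4. Forward: geranyl chloride gives the C3 aldehyde; Still–Gennari olefination, Sharpless epoxidation, acetoacetate-dianion alkylation at C6 and enol phosphate/Me3SiCH2 coupling build the acyclic precursor 14; then bicyclization, side chain and acetate.
5. Stereochemistry: C3 and C4 come from the Sharpless epoxide of the (Z)-allylic alcohol (C4 inverts, putting C19 axial); C5/C10 from the E alkene and C9 from the (Z)-allylsilane in a chair–chair transition state; C11=C12 (E) from the Takai–Utimoto olefination.

Key step: step 11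

Assumption: locants C1–C20 follow ent-labdane (andrographolide) numbering throughout, and 3-bromofuran-2(5H)-one (19) and the Still–Gennari propionate (4) are taken as catalogue compounds.

**Route**

Step 1
Reactants: 1 geranyl chloride
Product: 3 (4E)-6-chloro-4-methylhex-4-enal, via ozonide 2 (not isolated)
Conditions: O3 (1.0 equiv), CH2Cl2, −78 °C; then Me2S, −78 °C to rt
Reagents that add atoms: ozone, [O-][O+]=O
Why: Chemoselective ozonolysis with reductive work-up should cleave the remote, electron-rich trisubstituted alkene, because the other alkene is deactivated by the allylic chloride.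

Step 2
Reactants: 3 (4E)-6-chloro-4-methylhex-4-enal; 4 ethyl 2-[bis(2,2,2-trifluoroethoxy)phosphoryl]propanoate
Product: 5 ethyl (2Z,6E)-8-chloro-2,6-dimethylocta-2,6-dienoate
Conditions: KHMDS, 18-crown-6, THF, −78 °C
Reagents that add atoms: none
Why: Still–Gennari olefination should give the kinetic (Z)-α-methyl enoate, which places the future C19 cis to the chain.

Step 3
Reactants: 5 ethyl (2Z,6E)-8-chloro-2,6-dimethylocta-2,6-dienoate
Product: 6 (2Z,6E)-8-chloro-2,6-dimethylocta-2,6-dien-1-ol
Conditions: DIBAL-H (2.2 equiv), CH2Cl2, −78 °C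
Reagents that add atoms: none
Why: DIBAL-H 1,2-reduction of the conjugated ester should give the allylic alcohol with the allylic chloride left intact at low temperature.

Step 4
Reactants: 6 (2Z,6E)-8-chloro-2,6-dimethylocta-2,6-dien-1-ol
Product: 7 [(2S,3R)-3-[(3E)-5-chloro-3-methylpent-3-enyl]-2-methyloxiran-2-yl]methanol
Conditions: Ti(OiPr)4 (cat.), L-(+)-diethyl tartrate, t-BuOOH, 4 Å MS, CH2Cl2, −20 °C
Reagents that add atoms: tert-butyl hydroperoxide, CC(C)(C)OO
Why: Sharpless asymmetric epoxidation touches only the allylic-alcohol alkene, and the L-(+)-tartrate complex should deliver oxygen to the face that gives the (2S,3R)-epoxide, which fixes C3 (R) and the C4 configuration needed for the later inversion.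

Step 5
Reactants: 7 [(2S,3R)-3-[(3E)-5-chloro-3-methylpent-3-enyl]-2-methyloxiran-2-yl]methanol
Product: 8 tert-butyl{[(2S,3R)-3-[(3E)-5-chloro-3-methylpent-3-enyl]-2-methyloxiran-2-yl]methoxy}diphenylsilane
Conditions: TBDPSCl, imidazole, CH2Cl2, 0 °C
Reagents that add atoms: tert-butyl(chloro)diphenylsilane, CC(C)(C)[Si](Cl)(c1ccccc1)c1ccccc1
Why: Silylation of the primary alcohol gives a bulky, non-chelating and non-participating ether (unlike an acetate) for the later epoxide opening.

Step 6
Reactants: 8 tert-butyl{[(2S,3R)-3-[(3E)-5-chloro-3-methylpent-3-enyl]-2-methyloxiran-2-yl]methoxy}diphenylsilane; 9 methyl acetoacetate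
Product: 10 methyl (6E)-9-[(2R,3S)-3-(TBDPS-oxymethyl)-3-methyloxiran-2-yl]-7-methyl-3-oxonon-6-enoate
Conditions: 9, NaH then n-BuLi, THF, 0 °C; then 8, 0 °C to rt; aq. NH4Cl
Reagents that add atoms: none
Why: Weiler γ-alkylation of the acetoacetate dianion by SN2 displacement of the allylic chloride should join C6–C7 with the E alkene retained and the hindered epoxide untouched.

Step 7
Reactants: 10 methyl (6E)-9-[(2R,3S)-3-(TBDPS-oxymethyl)-3-methyloxiran-2-yl]-7-methyl-3-oxonon-6-enoate
Product: 11 methyl (2Z,6E)-3-(diethoxyphosphoryloxy)-9-[(2R,3S)-3-(TBDPS-oxymethyl)-3-methyloxiran-2-yl]-7-methylnona-2,6-dienoate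
Conditions: NaH, Et2O, 0 °C; then ClP(O)(OEt)2
Reagents that add atoms: diethyl chlorophosphate, CCOP(=O)(Cl)OCC
Why: O-phosphorylation of the chelated sodium enolate should give the (Z)-enol phosphate, which fixes the geometry of the future C8=C9 alkene.

Step 8
Reactants: 11 methyl (2Z,6E)-3-(diethoxyphosphoryloxy)-9-[(2R,3S)-3-(TBDPS-oxymethyl)-3-methyloxiran-2-yl]-7-methylnona-2,6-dienoate
Product: 12 methyl (2Z,6E)-9-[(2R,3S)-3-(TBDPS-oxymethyl)-3-methyloxiran-2-yl]-7-methyl-3-[(trimethylsilyl)methyl]nona-2,6-dienoate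
Conditions: Me3SiCH2MgCl, Ni(acac)2 (cat.), THF, 0 °C to rt
Reagents that add atoms: (trimethylsilyl)methylmagnesium chloride, C[Si](C)(C)C[Mg]Cl
Why: Nickel-catalysed Kumada-type coupling of the enol phosphate should proceed with retention and give the allylsilane with C11 cis to CH2SiMe3.

Step 9
Reactants: 12 methyl (2Z,6E)-9-[(2R,3S)-3-(TBDPS-oxymethyl)-3-methyloxiran-2-yl]-7-methyl-3-[(trimethylsilyl)methyl]nona-2,6-dienoate
Product: 13 (2Z,6E)-9-[(2R,3S)-3-(TBDPS-oxymethyl)-3-methyloxiran-2-yl]-7-methyl-3-[(trimethylsilyl)methyl]nona-2,6-dien-1-ol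
Conditions: DIBAL-H (2.2 equiv), CH2Cl2, −78 °C
Reagents that add atoms: none
Why: DIBAL-H reduction of the enoate removes the electron-withdrawing group from the allylsilane at a temperature where the trisubstituted epoxide and silyl ether should survive.

Step 10
Reactants: 13 (2Z,6E)-9-[(2R,3S)-3-(TBDPS-oxymethyl)-3-methyloxiran-2-yl]-7-methyl-3-[(trimethylsilyl)methyl]nona-2,6-dien-1-ol
Product: 14 (2Z,6E)-1-TBSO-9-[(2R,3S)-3-(TBDPS-oxymethyl)-3-methyloxiran-2-yl]-7-methyl-3-[(trimethylsilyl)methyl]nona-2,6-diene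
Conditions: TBSCl, imidazole, CH2Cl2, 0 °C
Reagents that add atoms: tert-butyl(chloro)dimethylsilane, CC(C)(C)[Si](C)(C)Cl
Why: Silylation masks the C11 hydroxyl as an ether that binds the Lewis acid poorly and can later be removed without touching the TBDPS group.

Step 11
Reactants: 14 (2Z,6E)-1-TBSO-9-[(2R,3S)-3-(TBDPS-oxymethyl)-3-methyloxiran-2-yl]-7-methyl-3-[(trimethylsilyl)methyl]nona-2,6-diene
Product: 15 3-hydroxy-11-TBSO-19-TBDPSO-12,13,14,15,16-pentanor-ent-labd-8(17)-ene
Conditions: MeAlCl2 (2 equiv), CH2Cl2, −78 °C; aq. NaHCO3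
Reagents that add atoms: none
Why: MeAlCl2 activates the epoxide, the C5=C10 alkene attacks C4 anti to the breaking C4–O bond (ring A: 6-endo on the alkene, endo opening of the epoxide with C3 and C4 both in the ring), the C10 cation is captured by C9 of the allylsilane (ring B: 6-endo-trig), and loss of silicon from the β-silyl C8 cation leaves the C8=C17 methylene. The closest known reaction type is the Lewis acid-promoted epoxide-initiated cation–olefin (epoxy-polyene) bicyclization with an allylsilane terminator. C3 keeps the configuration from step 4 with its oxygen equatorial in the chair; C4 is inverted so that the Z substituent (CH2OTBDPS) becomes axial and cis to CH3-20; the E geometry of C5=C10 gives anti addition and the trans ring fusion; the (Z)-allylsilane places C11 equatorial at C9 in the chair–chair transition state. The step needs opening at the tertiary C4 and not at C3, which the cation-stabilising substitution and the six-membered transition state should secure, and termination only toward C17, which the silicon secures.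

Step 12
Reactants: 15 3-hydroxy-11-TBSO-19-TBDPSO-12,13,14,15,16-pentanor-ent-labd-8(17)-ene
Product: 16 19-TBDPSO-12,13,14,15,16-pentanor-ent-labd-8(17)-ene-3,11-diol
Conditions: CSA (cat.), MeOH/CH2Cl2, 0 °C
Reagents that add atoms: none
Why: Acid-catalysed methanolysis should cleave the less hindered primary TBS ether and leave the neopentyl TBDPS ether.

Step 13
Reactants: 16 19-TBDPSO-12,13,14,15,16-pentanor-ent-labd-8(17)-ene-3,11-diol
Product: 17 3-hydroxy-19-TBDPSO-12,13,14,15,16-pentanor-ent-labd-8(17)-en-11-al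
Conditions: TEMPO (cat.), PhI(OAc)2, CH2Cl2, rt
Reagents that add atoms: none
Why: TEMPO/PhI(OAc)2 oxidation should take the primary alcohol in preference to the hindered secondary C3 alcohol and is non-basic, so the β,γ-unsaturated aldehyde should not move into conjugation.

Step 14
Reactants: 17 3-hydroxy-19-TBDPSO-12,13,14,15,16-pentanor-ent-labd-8(17)-en-11-al
Product: 18 (11E)-3-hydroxy-19-TBDPSO-13,14,15,16-tetranor-ent-labda-8(17),11-dien-12-yl pinacol boronate
Conditions: Cl2CHBpin, CrCl2 (8 equiv), LiI, THF, rt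
Reagents that add atoms: 2-(dichloromethyl)-4,4,5,5-tetramethyl-1,3,2-dioxaborolane, ClC(Cl)B1OC(C)(C)C(C)(C)O1
Why: Takai–Utimoto olefination adds a geminal dichromium reagent to the aldehyde without base and should give the (E)-alkenylboronate, setting the C11=C12 geometry.

Step 15
Reactants: 18 (11E)-3-hydroxy-19-TBDPSO-13,14,15,16-tetranor-ent-labda-8(17),11-dien-12-yl pinacol boronate; 19 3-bromofuran-2(5H)-one
Product: 20 19-O-TBDPS-14-deoxy-11,12-didehydroandrographolide
Conditions: Pd(dppf)Cl2 (cat.), K3PO4, THF/H2O, rt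
Reagents that add atoms: none
Why: Suzuki–Miyaura coupling should join C12 to C13 of the preformed butenolide with retention of the E geometry under mild base.

Step 16
Reactants: 20 19-O-TBDPS-14-deoxy-11,12-didehydroandrographolide
Product: 21 14-deoxy-11,12-didehydroandrographolide
Conditions: HF·pyridine, pyridine/THF, 0 °C to rt
Reagents that add atoms: none
Why: Fluoride-mediated desilylation under mildly acidic conditions should free the C19 hydroxyl without harming the dienyl butenolide.

Step 17
Reactants: 21 14-deoxy-11,12-didehydroandrographolide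
Product: 22 19-O-acetyl-14-deoxy-11,12-didehydroandrographolide (target)
Conditions: Ac2O (1.1 equiv), 2,4,6-collidine, CH2Cl2, −20 °C to 0 °C
Reagents that add atoms: acetic anhydride, CC(=O)OC(C)=O
Why: Kinetically controlled acylation should take the primary C19 hydroxyl in preference to the secondary C3 hydroxyl flanked by the quaternary C4.

**Compound list**
1 | geranyl chloride, (2E)-1-chloro-3,7-dimethylocta-2,6-diene | ClC/C=C(\C)CCC=C(C)C | starting material
2 | ozonide, 3-[(3E)-5-chloro-3-methylpent-3-enyl]-5,5-dimethyl-1,2,4-trioxolane | ClC/C=C(\C)CCC1OOC(C)(C)O1 | intermediate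
3 | (4E)-6-chloro-4-methylhex-4-enal | ClC/C=C(\C)CCC=O | intermediate
4 | ethyl 2-[bis(2,2,2-trifluoroethoxy)phosphoryl]propanoate | CCOC(=O)C(C)P(=O)(OCC(F)(F)F)OCC(F)(F)F | starting material
5 | ethyl (2Z,6E)-8-chloro-2,6-dimethylocta-2,6-dienoate | ClC/C=C(\C)CC/C=C(/C)C(=O)OCC | intermediate
6 | (2Z,6E)-8-chloro-2,6-dimethylocta-2,6-dien-1-ol | ClC/C=C(\C)CC/C=C(/C)CO | intermediate
7 | [(2S,3R)-3-[(3E)-5-chloro-3-methylpent-3-enyl]-2-methyloxiran-2-yl]methanol (CH2OH cis to the chain) | ClC/C=C(\C)CC[C@H]1O[C@@]1(C)CO | intermediate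
8 | TBDPS ether of 7 | ClC/C=C(\C)CC[C@H]1O[C@@]1(C)CO[Si](c1ccccc1)(c1ccccc1)C(C)(C)C | intermediate
9 | methyl acetoacetate | COC(=O)CC(C)=O | starting material
10 | methyl (6E)-9-[(2R,3S)-3-(TBDPS-oxymethyl)-3-methyloxiran-2-yl]-7-methyl-3-oxonon-6-enoate | COC(=O)CC(=O)CC/C=C(\C)CC[C@H]1O[C@@]1(C)CO[Si](c1ccccc1)(c1ccccc1)C(C)(C)C | intermediate
11 | (2Z)-enol diethyl phosphate of 10 | COC(=O)/C=C(\OP(=O)(OCC)OCC)CC/C=C(\C)CC[C@H]1O[C@@]1(C)CO[Si](c1ccccc1)(c1ccccc1)C(C)(C)C | intermediate
12 | (2Z,6E)-allylsilane ester (CO2Me cis to CH2SiMe3) | COC(=O)/C=C(\C[Si](C)(C)C)CC/C=C(\C)CC[C@H]1O[C@@]1(C)CO[Si](c1ccccc1)(c1ccccc1)C(C)(C)C | intermediate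
13 | (2Z,6E)-allylsilane allylic alcohol | OC/C=C(\C[Si](C)(C)C)CC/C=C(\C)CC[C@H]1O[C@@]1(C)CO[Si](c1ccccc1)(c1ccccc1)C(C)(C)C | intermediate
14 | TBS ether of 13, the cyclization precursor | CC(C)(C)[Si](C)(C)OC/C=C(\C[Si](C)(C)C)CC/C=C(\C)CC[C@H]1O[C@@]1(C)CO[Si](c1ccccc1)(c1ccccc1)C(C)(C)C | intermediate
15 | 3-hydroxy-11-TBSO-19-TBDPSO-12,13,14,15,16-pentanor-ent-labd-8(17)-ene (trans-decalin; 3-OH equatorial; 3-OH, C19, C20 and C11 on one face; H3, H5, H9 and C18 on the other) | C=C1CC[C@@H]2[C@](C)(CO[Si](c3ccccc3)(c3ccccc3)C(C)(C)C)[C@H](O)CC[C@@]2(C)[C@@H]1CO[Si](C)(C)C(C)(C)C | intermediate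
16 | 19-TBDPSO-12,13,14,15,16-pentanor-ent-labd-8(17)-ene-3,11-diol (configuration as 15) | C=C1CC[C@@H]2[C@](C)(CO[Si](c3ccccc3)(c3ccccc3)C(C)(C)C)[C@H](O)CC[C@@]2(C)[C@@H]1CO | intermediate
17 | 3-hydroxy-19-TBDPSO-12,13,14,15,16-pentanor-ent-labd-8(17)-en-11-al (CHO equatorial at C9) | C=C1CC[C@@H]2[C@](C)(CO[Si](c3ccccc3)(c3ccccc3)C(C)(C)C)[C@H](O)CC[C@@]2(C)[C@@H]1C=O | intermediate
18 | (11E)-alkenyl pinacol boronate at C12 | C=C1CC[C@@H]2[C@](C)(CO[Si](c3ccccc3)(c3ccccc3)C(C)(C)C)[C@H](O)CC[C@@]2(C)[C@@H]1/C=C/B1OC(C)(C)C(C)(C)O1 | intermediate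
19 | 3-bromofuran-2(5H)-one | O=C1OCC=C1Br | starting material
20 | 19-O-TBDPS-14-deoxy-11,12-didehydroandrographolide | C=C1CC[C@@H]2[C@](C)(CO[Si](c3ccccc3)(c3ccccc3)C(C)(C)C)[C@H](O)CC[C@@]2(C)[C@@H]1/C=C/C1=CCOC1=O | intermediate
21 | 14-deoxy-11,12-didehydroandrographolide | C=C1CC[C@@H]2[C@](C)(CO)[C@H](O)CC[C@@]2(C)[C@@H]1/C=C/C1=CCOC1=O | intermediate
22 | 19-O-acetyl-14-deoxy-11,12-didehydroandrographolide | C=C1CC[C@@H]2[C@](C)(COC(C)=O)[C@H](O)CC[C@@]2(C)[C@@H]1/C=C/C1=CCOC1=O | target

**Step count and risks**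
Total steps: 17. Longest linear sequence: 17 steps (1 to 22).

Most likely to fail, first: the bicyclization of step 11. The opened epoxide may collapse by 1,2-hydride shift to a C3 ketone or be attacked at C3 to give a five-membered ring. The γ-silyl allylic ether may also fragment by 1,4-elimination to a diene, or lose silicon by protonation before ring B closes. The fallback sets out from β-keto ester 10 and comes back at diol 16. The epoxide-initiated bicyclization is run on 10 itself (SnCl4, CH2Cl2, −78 °C), whose enol is a terminator that tolerates the Lewis acid, to give the bicyclic hydroxy β-keto ester F1 with the C8 ketone. The methylene is then made after ring formation: one equivalent of NaH and PhNTf2 give the enol triflate F2, palladium-catalysed coupling with Me3SiCH2MgCl gives the γ-silyl enoate F3, and fluoride-induced deconjugative protodesilylation (CsF, wet DMF) gives the β,γ-unsaturated ester F4 with the exocyclic alkene and the C9 hydrogen on the face away from CH3-20. DIBAL-H reduction of the ester then gives 16.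

Second: the coupling of step 8. The Grignard reagent or its magnesium salts may open or rearrange the trisubstituted epoxide, and the enol phosphate may be reduced instead of coupled. The fallback sets out from 10 and comes back at 12. The sodium enolate of 10 is trapped with PhNTf2 as the (Z)-enol triflate F5, and a Stille coupling with tributyl[(trimethylsilyl)methyl]stannane (Pd(PPh3)4, LiCl, THF, 60 °C) puts in the silylmethyl group under neutral, magnesium-free conditions.

Third: the olefination of step 14. Addition of the bulky geminal dichromium reagent to the hindered α-branched aldehyde may be slow, and the β,γ-unsaturated aldehyde may epimerise at C9 or move into conjugation while it waits. The fallback sets out from 17 and comes back at 20, bypassing 18. A fast, non-basic titanium methylenation (Petasis reagent Cp2TiMe2, toluene, 65 °C) gives the C9-vinyl compound F6, and a Heck reaction of its terminal alkene with 19 (Pd(OAc)2, P(o-tol)3, Ag2CO3, DMF) builds the (E)-C11=C12 bond and attaches the butenolide in one operation.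

**Further compounds**
F1 | step 11 | methyl 3-hydroxy-8-oxo-19-TBDPSO-12,13,14,15,16,17-hexanor-ent-labdan-11-oate (bicyclic hydroxy β-keto ester) | O=C1CC[C@@H]2[C@](C)(CO[Si](c3ccccc3)(c3ccccc3)C(C)(C)C)[C@H](O)CC[C@@]2(C)[C@@H]1C(=O)OC
F2 | step 11 | enol triflate of F1 (C8–OTf, C8=C9) | FC(F)(F)S(=O)(=O)OC=1CC[C@@H]2[C@](C)(CO[Si](c3ccccc3)(c3ccccc3)C(C)(C)C)[C@H](O)CC[C@@]2(C)C=1C(=O)OC
F3 | step 11 | γ-silyl enoate (C8–CH2SiMe3, C8=C9–CO2Me) | C[Si](C)(C)CC=1CC[C@@H]2[C@](C)(CO[Si](c3ccccc3)(c3ccccc3)C(C)(C)C)[C@H](O)CC[C@@]2(C)C=1C(=O)OC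
F4 | step 11 | methyl 3-hydroxy-19-TBDPSO-12,13,14,15,16-pentanor-ent-labd-8(17)-en-11-oate | C=C1CC[C@@H]2[C@](C)(CO[Si](c3ccccc3)(c3ccccc3)C(C)(C)C)[C@H](O)CC[C@@]2(C)[C@@H]1C(=O)OC
F5 | step 8 | (2Z)-enol triflate of 10 | COC(=O)/C=C(\OS(=O)(=O)C(F)(F)F)CC/C=C(\C)CC[C@H]1O[C@@]1(C)CO[Si](c1ccccc1)(c1ccccc1)C(C)(C)C
F6 | step 14 | 3-hydroxy-19-TBDPSO-13,14,15,16-tetranor-ent-labda-8(17),11-diene (C9-vinyl compound) | C=C1CC[C@@H]2[C@](C)(CO[Si](c3ccccc3)(c3ccccc3)C(C)(C)C)[C@H](O)CC[C@@]2(C)[C@@H]1C=C
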